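## Analysis of the target

The target is a trans-fused 2-oxohexahydroindene, numbered as that ring system. Ring B is the cyclopentanone C7a–C1–C2(=O)–C3–C3a, with ethyl on C1 and methyl on C3. Ring A is the cyclohexene C3a–C4–C5–C6=C7–C7a, with ethyl and carboxyl on C4, ethyl and (E)-styryl on C5, and ethyl on C7.

It has six contiguous stereocentres (C1, C3, C3a, C4, C5, C7a). On ring B the substituents alternate faces all round (C1-ethyl, C7a–C7, C3a–C4, C3-methyl: all-trans). Since C1 and C3 are α to the ketone and all-trans is the all-pseudo-equatorial arrangement, these two centres can be left to equilibration.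

On ring A, C4 and C5 are adjacent quaternary carbons. The carboxyl group is cis to the styryl group and to the C7a–C1 bond and trans to the C3a–C3 bond; the two ethyl groups are cis to each other.

Sensitive points are the γ,δ-unsaturated acid (acid would lactonise it onto C6=C7), the styrene (no hydrogenation, no strong electrophiles), the enolisable ketone, and a neopentyl-type carboxyl that cannot be esterified or saponified by acyl transfer.

The hard part is the pair of vicinal quaternary carbons C4/C5, which must be set relative to C3a and C7a. The route rests on one feature: the carboxyl carbon, C4, C5 and C6=C7 form a γ,δ-unsaturated acid spanning both quaternary carbons. That is the product pattern of a [3,3] shift of an allyl ketene acetal, and tying the ester oxygen to C7 turns the precursor into a δ-lactone.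

## Retrosynthetic reasoning

**33 from 32.** No skeletal bond is cut. The C4 carboxyl is carried as the allyl ester 32, because an acid flanked by two quaternary carbons cannot be unmasked by saponification. The last step must leave C1/C3, the alkenes and the free acid untouched, which a neutral palladium-catalysed deallylation does.

**32 from 29.** The C1–C2 bond of ring B is cut. C2 is an acyl carbon and can be an acyl radical from selenoester 29; C1 is then the inner carbon of a propenyl group on C7a, and the 5-exo closure also turns the propenyl group into the C1 ethyl. Cutting here leaves C3a and C7a as ordinary substituted carbons of a monocyclic cyclohexene. A cut at C3a–C3 or C7a–C1 would mean forming a bond to a ring-A stereocentre late. The forward step has to close a trans-fused five-membered ring and set C1, which can also be corrected by equilibration.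

**29 from 25.** Functional-group changes only: selenoester 29 from acid 28, from alcohol 27, from silyl ether 26, which is the allyl ester of acid 25.

**25 from 22 (key disconnection).** The C4–C5 bond of ring A is cut and the carboxyl oxygen is reconnected to C7, giving δ-lactone 22. This is the only cut that makes both quaternary carbons in one intramolecular event. The stereochemical problem is moved to a tertiary carbinol (C7) and an alkene geometry (C6=C5), both easier to control. Cuts at C5–C6 or C3a–C4 would leave one quaternary centre to be made earlier by an intermolecular alkylation. The forward step has to enolise C4, silylate on oxygen, and rearrange through the boat that the ring enforces.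

**22 from 21 from 20.** The lactone is not made by acylating the tertiary dienylic alcohol, since acidic or strongly activating conditions would ionise it. Instead the C4 carboxyl is carried at the alcohol level (diol 21, from tert-butyl ester 20) and the ring is closed by oxidation through the lactol.

**20 from 17 and 18.** The sp2–sp2 bond between C5 and the styryl group is cut, giving alkyne 17 and alkenyl bromide 18. Syn addition of H–metal across the alkyne defines the trisubstituted C6=C5 geometry. Carrying a slim alkyne instead of the diene through the earlier steps also serves the stereocontrol at C7.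

**17 from 14 (through 16 and 15).** The propenyl C=C is cut (Wittig) and C1 is reconnected as the carbonyl of a δ-lactone whose ring oxygen is the C2 oxygen (14). This places C3, C3a and C7a in one six-membered ring, and their required relationship there is all-trans.

**14 from 5, 10 and 9.** Two bonds are cut: C3a–C4 (conjugate addition of the enolate of ester 10 to lactone 5) and C7a–C7 (aldol addition of the resulting lactone enolate to ynone 9). On the ring of 5 the nucleophile enters anti to the C3 methyl and the electrophile anti to the new C3a substituent, which is what the target needs. C7 follows from a closed chair transition state in which the alkynyl group is the small substituent. C4 need not be controlled, since the key step planarises it.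

**5 from 1; 9 from 6 and 7.** Lactone 5 comes from hydroxy ester 1 by (Z)-olefination of aldehyde 3 and ring closure, so C3 is taken from the chiral pool. Ynone 9 is an acetylide acylation.

## Alternatives that were turned down

**Alternative 1:** This cuts C3a–C7a inside ring B and forms it by a reductive Nazarov cyclisation. The Lewis-acid complex of the acyclic (E,E)-dienone A2 would close by conrotation, joining the two β-carbons trans. A silane would then reduce the oxyallyl cation to the all-trans cyclopentanone A1.
- *For:* ring B and the trans ring-fusion pair come in one step from an easily assembled acyclic ketone, and the trans relationship follows from orbital symmetry.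
- *Against:* the absolute sense of conrotation must be relayed from a single silyloxy stereocentre on a side chain, which is weak control. β-Alkyl dienones without polarising groups cyclise sluggishly, and the allylic silyloxy group can be lost by elimination. Above all, A1 contains none of ring A: the quaternary pair C4/C5 would still have to be built from two oxygenated side chains, with stepwise stereocontrol.
- *Comparison:* on the ring-fusion pair this alternative is stronger, one step against a template and a three-component coupling. The chosen strategy spends its key step on the hardest feature and sets both quaternary centres at once.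

**Alternative 2:** This cuts C3a–C4 and forms ring A by Favorskii contraction. Methoxide would convert the α-bromo cycloheptenone A4 (carbonyl between C3a and C4, bromide on C4) through a cyclopropanone into the methyl ester A3.
- *For:* the carboxyl group lands directly on the quaternary C4, the cyclopropanone should open toward the less substituted carbanion (C3a), and the skeleton including ring B is complete at that point. The endgame would be only ketal and ester cleavage, which is shorter than the six steps that follow the chosen key step.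
- *Against:* A4 must already contain the C5 quaternary centre in a seven-membered ring and a tertiary bromide next to it, which invites elimination. Bromination at a fully substituted α-carbon must be regio- and stereoselective. In methanol a tertiary α-bromo ketone tends to react through an oxyallyl species, so the inversion at C4 needed for stereospecificity is not secured. C3a is reprotonated without guarantee of the trans fusion.
- *Comparison:* the chosen strategy sets C4 and C5 together by a concerted shift whose outcome is fixed by geometry. The Favorskii route sets C4 alone and pushes C5 and a seven-membered ring into the precursor.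

**Alternative 3:** This cuts C5–C6 and forms ring A by an intramolecular Heck reaction. Zerovalent palladium would insert into the C–I bond of the (Z)-alkenyl iodide A6. The alkenylpalladium would add 6-exo to the trisubstituted alkene, creating C5, and β-hydride elimination toward the benzylic CH2 would give the (E)-styryl group of A5.
- *For:* the step is catalytic, forms ring A and the C5 quaternary centre and unveils the styryl group at once. The elimination can go only one way because C5 has no hydrogen, and ring B with its ketone can be in place. On mildness and convergence at a late stage it is at least as strong as the chosen step.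
- *Against:* C4 must already be quaternary, so one of the two hard centres is made elsewhere by enolate alkylation next to C3a. The C5 configuration depends on which alkene face inserts, and the controlling neighbour (C4) carries ethyl and ester groups of similar size. The alkene is neopentyl-hindered.
- *Comparison:* the chosen strategy does not depend on facial selectivity: the C4/C5 relationship is dictated by the boat transition state and the alkene geometry.

Key step: step 13

Remark: C4 (compounds 12–23) and the lactol carbon of 15 arise without control; C4 is planarised in step 13 and the lactol carbon becomes an alkene carbon in step 8, so both are left open in names and SMILES.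

Remark: the propenyl group is carried as the (Z)-isomer from the Wittig step; it is a spectator in step 13 and its geometry is lost when C1 becomes sp3 in step 18.

Remark: the all-trans arrangement on ring B is taken to be the thermodynamic one, because each α-substituent is then pseudo-equatorial, whereas a cis substituent nearly eclipses C4 or C7.

## Route

Step 1
Reactants: 1 methyl (R)-3-hydroxy-2-methylpropanoate
Product: 2 methyl (R)-3-(tert-butyldimethylsilyloxy)-2-methylpropanoate
Conditions: t-BuMe2SiCl, imidazole, CH2Cl2, 0 °C → rt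
Reagents that add atoms: tert-butyldimethylsilyl chloride, CC(C)(C)[Si](C)(C)Cl
Why: Silyl ether formation on the primary alcohol; the weakly basic conditions leave the α-stereocentre (future C3) untouched.

Step 2
Reactants: 2 methyl (R)-3-(tert-butyldimethylsilyloxy)-2-methylpropanoate
Product: 3 (R)-3-(tert-butyldimethylsilyloxy)-2-methylpropanal
Conditions: i-Bu2AlH (1.1 equiv), CH2Cl2, −78 °C; aq. KNaC4H4O6 (potassium sodium tartrate)
Reagents that add atoms: none
Why: Partial ester reduction; the tetrahedral aluminium hemiacetal is stable at −78 °C and releases the aldehyde on work-up. The configurationally labile aldehyde is used at once without chromatography.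

Step 3
Reactants: 3 (R)-3-(tert-butyldimethylsilyloxy)-2-methylpropanal
Product: 4 methyl (2Z,4S)-5-(tert-butyldimethylsilyloxy)-4-methylpent-2-enoate
Conditions: (CF3CH2O)2P(O)CH2CO2Me, KN(SiMe3)2, 18-crown-6, THF, −78 °C
Reagents that add atoms: methyl bis(2,2,2-trifluoroethyl)phosphonoacetate, COC(=O)CP(=O)(OCC(F)(F)F)OCC(F)(F)F
Why: Still–Gennari olefination; the trifluoroethyl phosphonate under dissociating conditions gives the (Z)-enoate that ring closure requires. The low temperature avoids epimerisation next to the aldehyde.

Step 4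
Reactants: 4 methyl (2Z,4S)-5-(tert-butyldimethylsilyloxy)-4-methylpent-2-enoate
Product: 5 (S)-5-methyl-5,6-dihydro-2H-pyran-2-one
Conditions: TsOH·H2O (cat.), MeOH, rt; then PhMe, 60 °C
Reagents that add atoms: none
Why: Acid-catalysed desilylation followed by lactonisation (intramolecular transesterification) of the (Z)-δ-hydroxy enoate; closure of the six-membered ring is fast and does not involve the stereocentre.

Step 5
Reactants: 6 but-1-yne; 7 N-methoxy-N-methylpropanamide
Product: 9 hept-4-yn-3-one, via but-1-ynyllithium 8 (not isolated)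
Conditions: n-BuLi, THF, −78 °C; then 7, −78 → 0 °C; aq. NH4Cl
Reagents that add atoms: none
Why: Weinreb ketone synthesis; the chelated tetrahedral adduct survives until work-up, so the acetylide adds only once.

Step 6
Reactants: 10 tert-butyl butanoate; 5 (S)-5-methyl-5,6-dihydro-2H-pyran-2-one; 9 hept-4-yn-3-one
Product: 14 tert-butyl 2-[5-methyl-2-oxo-3-(3-trimethylsilyloxyhept-4-yn-3-yl)oxan-4-yl]butanoate (ring substituents all-trans), via ester lithium enolate 11 (not isolated), via lactone lithium enolate 12 (not isolated), via lithium aldolate 13 (not isolated)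
Conditions: LiN(i-Pr)2 (1.05 equiv), THF, −78 °C, 10; then 5, −78 °C; then 9, −78 °C; then Me3SiCl, −78 → −20 °C
Reagents that add atoms: chlorotrimethylsilane, C[Si](C)(C)Cl
Why: Tandem Michael addition–aldol addition on a cyclic enoate. The ester enolate adds to C3a anti to the C3 methyl group, the lactone enolate then reacts at C7a anti to the new C3a substituent, and in the closed chair transition state the ketone places ethyl equatorial and the slim alkynyl group axial, which sets C7 as required. C4 is formed without control, and O-silylation of the tertiary aldolate blocks retro-aldol cleavage.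

Step 7
Reactants: 14 tert-butyl 2-[5-methyl-2-oxo-3-(3-trimethylsilyloxyhept-4-yn-3-yl)oxan-4-yl]butanoate
Product: 15 tert-butyl 2-[2-hydroxy-5-methyl-3-(3-trimethylsilyloxyhept-4-yn-3-yl)oxan-4-yl]butanoate (lactol as an anomer mixture)
Conditions: i-Bu2AlH (1.2 equiv), PhMe, −78 °C; aq. KNaC4H4O6
Reagents that add atoms: none
Why: Lactone-to-lactol reduction; at −78 °C the tert-butyl ester, the silyl ether and the alkyne are not attacked.

Step 8
Reactants: 15 tert-butyl 2-[2-hydroxy-5-methyl-3-(3-trimethylsilyloxyhept-4-yn-3-yl)oxan-4-yl]butanoate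
Product: 16 tert-butyl 2,5-diethyl-3-(1-hydroxypropan-2-yl)-4-[(Z)-prop-1-enyl]-5-trimethylsilyloxynon-6-ynoate
Conditions: EtPPh3Br, KN(SiMe3)2, THF, 0 °C; then 15, −78 → 0 °C
Reagents that add atoms: ethyltriphenylphosphonium bromide, CC[P+](c1ccccc1)(c1ccccc1)c1ccccc1.[Br-]
Why: Wittig olefination of the lactol through its open hydroxy aldehyde form; the unstabilised ylide gives the (Z)-propenyl group on C7a and frees the C2 hydroxyl. The silyl ether on C7 rules out retro-aldol cleavage. At or below 0 °C olefination should outrun both enolisation at C7a and attack of the liberated alkoxide on the tert-butyl ester.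

Step 9
Reactants: 16 tert-butyl 2,5-diethyl-3-(1-hydroxypropan-2-yl)-4-[(Z)-prop-1-enyl]-5-trimethylsilyloxynon-6-ynoate
Product: 17 tert-butyl 3-[1-(tert-butyldimethylsilyloxy)propan-2-yl]-2,5-diethyl-4-[(Z)-prop-1-enyl]-5-trimethylsilyloxynon-6-ynoate
Conditions: t-BuMe2SiCl, imidazole, CH2Cl2, rt
Reagents that add atoms: tert-butyldimethylsilyl chloride, CC(C)(C)[Si](C)(C)Cl
Why: Silyl ether formation on the only free (primary) hydroxyl, giving a C2 protecting group that survives hydride, strong base and heat.

Step 10
Reactants: 17 tert-butyl 3-[1-(tert-butyldimethylsilyloxy)propan-2-yl]-2,5-diethyl-4-[(Z)-prop-1-enyl]-5-trimethylsilyloxynon-6-ynoate; 18 (E)-(2-bromoethenyl)benzene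
Product: 20 tert-butyl (6E,8E)-3-[1-(tert-butyldimethylsilyloxy)propan-2-yl]-2,5,7-triethyl-9-phenyl-4-[(Z)-prop-1-enyl]-5-trimethylsilyloxynona-6,8-dienoate, via alkenylzirconocene chloride 19 (not isolated)
Conditions: Cp2Zr(H)Cl, THF, rt → 40 °C; then ZnCl2, Pd(PPh3)4 (5 mol %), 18, THF, rt
Reagents that add atoms: none
Why: Hydrozirconation followed by Negishi cross-coupling. The Zr–H bond adds syn with zirconium on the alkyne carbon remote from the quaternary C7, so after coupling the styryl group sits on C5 trans to C7 (E). ZnCl2 passes the alkenyl group on to palladium, and the coupling retains both alkene geometries.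

Step 11
Reactants: 20 tert-butyl (6E,8E)-3-[1-(tert-butyldimethylsilyloxy)propan-2-yl]-2,5,7-triethyl-9-phenyl-4-[(Z)-prop-1-enyl]-5-trimethylsilyloxynona-6,8-dienoate
Product: 21 (6E,8E)-3-[1-(tert-butyldimethylsilyloxy)propan-2-yl]-2,5,7-triethyl-9-phenyl-4-[(Z)-prop-1-enyl]nona-6,8-diene-1,5-diol
Conditions: LiAlH4, Et2O, 0 °C → rt; then K2CO3, MeOH, rt
Reagents that add atoms: none
Why: Hydride reduction of the tert-butyl ester to the primary alcohol; the diene is inert to LiAlH4. Basic methanolysis then removes the trimethylsilyl ether from C7 and leaves the primary tert-butyldimethylsilyl ether in place.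

Step 12
Reactants: 21 (6E,8E)-3-[1-(tert-butyldimethylsilyloxy)propan-2-yl]-2,5,7-triethyl-9-phenyl-4-[(Z)-prop-1-enyl]nona-6,8-diene-1,5-diol
Product: 22 4-[1-(tert-butyldimethylsilyloxy)propan-2-yl]-3,6-diethyl-6-[(1E,3E)-2-ethyl-4-phenylbuta-1,3-dienyl]-5-[(Z)-prop-1-enyl]oxan-2-one (dienyl cis to the C3a side chain and trans to the propenyl group)
Conditions: (n-Pr4N)RuO4 (5 mol %), N-methylmorpholine N-oxide, 4 Å molecular sieves, CH2Cl2, rt
Reagents that add atoms: none
Why: Oxidative lactonisation of a 1,5-diol (Ley–Griffith oxidation). The primary alcohol goes to the aldehyde, which closes to the lactol with the tertiary hydroxyl and is oxidised on to the δ-lactone. The medium is neutral, so the ionisable tertiary dienylic C–O bond is never exposed to acid or to an acylating agent.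

Step 13
Reactants: 22 4-[1-(tert-butyldimethylsilyloxy)propan-2-yl]-3,6-diethyl-6-[(1E,3E)-2-ethyl-4-phenylbuta-1,3-dienyl]-5-[(Z)-prop-1-enyl]oxan-2-one
Product: 25 6-[1-(tert-butyldimethylsilyloxy)propan-2-yl]-1,2,4-triethyl-2-[(E)-2-phenylethenyl]-5-[(Z)-prop-1-enyl]cyclohex-3-ene-1-carboxylic acid, via silyl ketene acetal 23 (not isolated), via trimethylsilyl ester 24 (not isolated)
Conditions: Me3SiCl/Et3N, LiN(i-Pr)2, THF, −78 °C → rt; then PhMe, 90 °C; then aq. citric acid, THF
Reagents that add atoms: none
Why: The amide base removes the single α-proton at C4 and the enolate is silylated on oxygen to the endocyclic silyl ketene acetal 23, whose geometry is fixed by the lactone ring (Ireland–Claisen rearrangement in its lactone ring-contraction form). On warming, 23 undergoes a concerted suprafacial [3,3] shift: C4 bonds to C5, the C7–O bond breaks and the alkene moves to C6=C7, giving silyl ester 24, which is hydrolysed on work-up. The closest known reaction type is the enolate Claisen ring contraction of 6-alkenyl δ-lactones and their 1,4-dioxan-2-one analogues to cyclohexene- and dihydropyran-carboxylic acids. Ring A (C4–C5–C6–C7–C7a–C3a) closes through a boat-like, bicyclo[2.2.2]-type transition state, the only one open because the C3a–C7a bridge ties the ketene acetal to the allyl unit. C4 is controlled by the C7 stereocentre: the new bond forms on the lactone face that carries the dienyl group, so the carboxyl ends trans to the C3a side chain and cis to the C7a propenyl group. C5 is controlled by the (E) geometry of C6=C5: in the boat the substituent trans to C7 (styryl) ends cis to the carboxyl and the C5 ethyl ends cis to the C4 ethyl. The step needs chemoselectivity over ionisation of the tertiary dienylic ester and over Cope rearrangement of the 1,5-diene formed by the propenyl group and C6=C5; the basic aprotic medium and a temperature well below the Cope range should secure this. Because the shift is unimolecular, full substitution at both termini is tolerated.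

Step 14
Reactants: 25 6-[1-(tert-butyldimethylsilyloxy)propan-2-yl]-1,2,4-triethyl-2-[(E)-2-phenylethenyl]-5-[(Z)-prop-1-enyl]cyclohex-3-ene-1-carboxylic acid
Product: 26 prop-2-enyl 6-[1-(tert-butyldimethylsilyloxy)propan-2-yl]-1,2,4-triethyl-2-[(E)-2-phenylethenyl]-5-[(Z)-prop-1-enyl]cyclohex-3-ene-1-carboxylate
Conditions: CH2=CHCH2Br, Cs2CO3, DMF, rt
Reagents that add atoms: allyl bromide, C=CCBr
Why: O-Alkylation of the caesium carboxylate (SN2 at the allyl bromide); the reaction takes place at oxygen, so the steric shielding of the acyl carbon does not matter.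

Step 15
Reactants: 26 prop-2-enyl 6-[1-(tert-butyldimethylsilyloxy)propan-2-yl]-1,2,4-triethyl-2-[(E)-2-phenylethenyl]-5-[(Z)-prop-1-enyl]cyclohex-3-ene-1-carboxylate
Product: 27 prop-2-enyl 1,2,4-triethyl-6-(1-hydroxypropan-2-yl)-2-[(E)-2-phenylethenyl]-5-[(Z)-prop-1-enyl]cyclohex-3-ene-1-carboxylate
Conditions: HF·pyridine, pyridine, THF, 0 °C → rt
Reagents that add atoms: none
Why: Fluoride-mediated desilylation under buffered, non-basic conditions; no alkoxide is formed, so the freed hydroxyl does not lactonise onto the neighbouring ester.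

Step 16
Reactants: 27 prop-2-enyl 1,2,4-triethyl-6-(1-hydroxypropan-2-yl)-2-[(E)-2-phenylethenyl]-5-[(Z)-prop-1-enyl]cyclohex-3-ene-1-carboxylate
Product: 28 2-{2,3,5-triethyl-3-[(E)-2-phenylethenyl]-2-(prop-2-enyloxycarbonyl)-6-[(Z)-prop-1-enyl]cyclohex-4-en-1-yl}propanoic acid
Conditions: TEMPO (20 mol %), PhI(OAc)2, MeCN/pH 7 buffer, rt
Reagents that add atoms: water, O
Why: Oxoammonium-mediated oxidation of the primary alcohol through the aldehyde hydrate to the acid; alkenes are not touched. Any epimerisation at C3 on the way is corrected in step 18.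

Step 17
Reactants: 28 2-{2,3,5-triethyl-3-[(E)-2-phenylethenyl]-2-(prop-2-enyloxycarbonyl)-6-[(Z)-prop-1-enyl]cyclohex-4-en-1-yl}propanoic acid
Product: 29 Se-phenyl 2-{2,3,5-triethyl-3-[(E)-2-phenylethenyl]-2-(prop-2-enyloxycarbonyl)-6-[(Z)-prop-1-enyl]cyclohex-4-en-1-yl}propaneselenoate
Conditions: (PhSe)2, n-Bu3P, CH2Cl2, rt
Reagents that add atoms: diphenyl diselenide, c1ccccc1[Se][Se]c1ccccc1
Why: Selenoester formation through the acyloxyphosphonium salt (phosphine–diselenide activation of the acid); the C4 carboxyl is masked, so only the C2 acid reacts.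

Step 18
Reactants: 29 Se-phenyl 2-{2,3,5-triethyl-3-[(E)-2-phenylethenyl]-2-(prop-2-enyloxycarbonyl)-6-[(Z)-prop-1-enyl]cyclohex-4-en-1-yl}propaneselenoate
Product: 32 prop-2-enyl 1,4,5,7-tetraethyl-3-methyl-2-oxo-5-[(E)-2-phenylethenyl]-2,3,3a,4,5,7a-hexahydro-1H-indene-4-carboxylate (trans-fused and all-trans on ring B), via acyl radical 30 (not isolated), via secondary alkyl radical 31 (not isolated)
Conditions: n-Bu3SnH (slow addition), AIBN (cat.), PhH, 80 °C; then DBU, rt
Reagents that add atoms: none
Why: Acyl radical cyclisation in a tin hydride chain. Abstraction of PhSe gives acyl radical 30, which closes 5-exo-trig onto the inner propenyl carbon through a chair-like transition state to radical 31 and, after hydrogen transfer, the trans-fused cyclopentanone; closure onto the styryl group is geometrically impossible because that group is trans-1,3 to the radical-bearing chain. DBU then equilibrates C1 and C3 to the all-trans ketone, so the propenyl geometry and any C3 epimerisation in step 16 are without consequence.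

Step 19
Reactants: 32 prop-2-enyl 1,4,5,7-tetraethyl-3-methyl-2-oxo-5-[(E)-2-phenylethenyl]-2,3,3a,4,5,7a-hexahydro-1H-indene-4-carboxylate
Product: 33 1,4,5,7-tetraethyl-3-methyl-2-oxo-5-[(E)-2-phenylethenyl]-2,3,3a,4,5,7a-hexahydro-1H-indene-4-carboxylic acid (CNP0324606.3)
Conditions: Pd(PPh3)4 (5 mol %), morpholine, THF, rt
Reagents that add atoms: none
Why: Tsuji–Trost deallylation; zerovalent palladium ionises the allyl ester at the allyl carbon and morpholine traps the allyl fragment. The hindered acid is released without acid or base strong enough to lactonise it onto C6=C7 or to disturb C1/C3.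

## Compound list

1 | methyl (R)-3-hydroxy-2-methylpropanoate | COC(=O)[C@H](C)CO | starting material
2 | methyl (R)-3-(tert-butyldimethylsilyloxy)-2-methylpropanoate | COC(=O)[C@H](C)CO[Si](C)(C)C(C)(C)C | intermediate
3 | (R)-3-(tert-butyldimethylsilyloxy)-2-methylpropanal | O=C[C@H](C)CO[Si](C)(C)C(C)(C)C | intermediate
4 | methyl (2Z,4S)-5-(tert-butyldimethylsilyloxy)-4-methylpent-2-enoate | COC(=O)/C=C\[C@H](C)CO[Si](C)(C)C(C)(C)C | intermediate
5 | (S)-5-methyl-5,6-dihydro-2H-pyran-2-one | O=C1OC[C@@H](C)C=C1 | intermediate
6 | but-1-yne | CCC#C | starting material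
7 | N-methoxy-N-methylpropanamide | CCC(=O)N(C)OC | starting material
8 | but-1-ynyllithium | [Li]C#CCC | intermediate
9 | hept-4-yn-3-one | CCC(=O)C#CCC | intermediate
10 | tert-butyl butanoate | CCCC(=O)OC(C)(C)C | starting material
11 | lithium enolate of tert-butyl butanoate (ethyl trans to O–Li) | CC/C=C(/O[Li])OC(C)(C)C | intermediate
12 | lithium 4-(1-tert-butoxy-1-oxobutan-2-yl)-5-methyl-5,6-dihydro-4H-pyran-2-olate (4,5-trans) | [Li]OC1=C[C@@H](C(CC)C(=O)OC(C)(C)C)[C@H](C)CO1 | intermediate
13 | lithium alkoxide of tert-butyl 2-[3-(3-hydroxyhept-4-yn-3-yl)-5-methyl-2-oxooxan-4-yl]butanoate | O=C1OC[C@@H](C)[C@H](C(CC)C(=O)OC(C)(C)C)[C@H]1[C@@](O[Li])(CC)C#CCC | intermediate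
14 | tert-butyl 2-[5-methyl-2-oxo-3-(3-trimethylsilyloxyhept-4-yn-3-yl)oxan-4-yl]butanoate (ring substituents all-trans) | O=C1OC[C@@H](C)[C@H](C(CC)C(=O)OC(C)(C)C)[C@H]1[C@@](O[Si](C)(C)C)(CC)C#CCC | intermediate
15 | tert-butyl 2-[2-hydroxy-5-methyl-3-(3-trimethylsilyloxyhept-4-yn-3-yl)oxan-4-yl]butanoate | OC1OC[C@@H](C)[C@H](C(CC)C(=O)OC(C)(C)C)[C@H]1[C@@](O[Si](C)(C)C)(CC)C#CCC | intermediate
16 | tert-butyl 2,5-diethyl-3-(1-hydroxypropan-2-yl)-4-[(Z)-prop-1-enyl]-5-trimethylsilyloxynon-6-ynoate | OC[C@@H](C)[C@H](C(CC)C(=O)OC(C)(C)C)[C@H](/C=C\C)[C@@](O[Si](C)(C)C)(CC)C#CCC | intermediate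
17 | tert-butyl 3-[1-(tert-butyldimethylsilyloxy)propan-2-yl]-2,5-diethyl-4-[(Z)-prop-1-enyl]-5-trimethylsilyloxynon-6-ynoate | CC(C)(C)[Si](C)(C)OC[C@@H](C)[C@H](C(CC)C(=O)OC(C)(C)C)[C@H](/C=C\C)[C@@](O[Si](C)(C)C)(CC)C#CCC | intermediate
18 | (E)-(2-bromoethenyl)benzene | Br/C=C/c1ccccc1 | starting material
19 | alkenylzirconocene chloride from 17 (Cp2ZrCl on C5 of the target numbering, trans to C7) | CC(C)(C)[Si](C)(C)OC[C@@H](C)[C@H](C(CC)C(=O)OC(C)(C)C)[C@H](/C=C\C)[C@@](O[Si](C)(C)C)(CC)/C=C(CC)/[Zr](Cl)(C1C=CC=C1)C1C=CC=C1 | intermediate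
20 | tert-butyl (6E,8E)-3-[1-(tert-butyldimethylsilyloxy)propan-2-yl]-2,5,7-triethyl-9-phenyl-4-[(Z)-prop-1-enyl]-5-trimethylsilyloxynona-6,8-dienoate | CC(C)(C)[Si](C)(C)OC[C@@H](C)[C@H](C(CC)C(=O)OC(C)(C)C)[C@H](/C=C\C)[C@@](O[Si](C)(C)C)(CC)/C=C(CC)/C=C/c1ccccc1 | intermediate
21 | (6E,8E)-3-[1-(tert-butyldimethylsilyloxy)propan-2-yl]-2,5,7-triethyl-9-phenyl-4-[(Z)-prop-1-enyl]nona-6,8-diene-1,5-diol | CC(C)(C)[Si](C)(C)OC[C@@H](C)[C@H](C(CC)CO)[C@H](/C=C\C)[C@@](O)(CC)/C=C(CC)/C=C/c1ccccc1 | intermediate
22 | 4-[1-(tert-butyldimethylsilyloxy)propan-2-yl]-3,6-diethyl-6-[(1E,3E)-2-ethyl-4-phenylbuta-1,3-dienyl]-5-[(Z)-prop-1-enyl]oxan-2-one | O=C1O[C@](CC)(/C=C(CC)/C=C/c2ccccc2)[C@@H](/C=C\C)[C@H]([C@H](C)CO[Si](C)(C)C(C)(C)C)C1CC | intermediate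
23 | 4-[1-(tert-butyldimethylsilyloxy)propan-2-yl]-3,6-diethyl-6-[(1E,3E)-2-ethyl-4-phenylbuta-1,3-dienyl]-5-[(Z)-prop-1-enyl]-2-trimethylsilyloxy-5,6-dihydro-4H-pyran | C[Si](C)(C)OC1=C(CC)[C@@H]([C@H](C)CO[Si](C)(C)C(C)(C)C)[C@H](/C=C\C)[C@@](CC)(/C=C(CC)/C=C/c2ccccc2)O1 | intermediate
24 | trimethylsilyl 6-[1-(tert-butyldimethylsilyloxy)propan-2-yl]-1,2,4-triethyl-2-[(E)-2-phenylethenyl]-5-[(Z)-prop-1-enyl]cyclohex-3-ene-1-carboxylate | CCC1=C[C@@](/C=C/c2ccccc2)(CC)[C@](CC)(C(=O)O[Si](C)(C)C)[C@@H]([C@H](C)CO[Si](C)(C)C(C)(C)C)[C@@H]1/C=C\C | intermediate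
25 | 6-[1-(tert-butyldimethylsilyloxy)propan-2-yl]-1,2,4-triethyl-2-[(E)-2-phenylethenyl]-5-[(Z)-prop-1-enyl]cyclohex-3-ene-1-carboxylic acid | CCC1=C[C@@](/C=C/c2ccccc2)(CC)[C@](CC)(C(=O)O)[C@@H]([C@H](C)CO[Si](C)(C)C(C)(C)C)[C@@H]1/C=C\C | intermediate
26 | prop-2-enyl 6-[1-(tert-butyldimethylsilyloxy)propan-2-yl]-1,2,4-triethyl-2-[(E)-2-phenylethenyl]-5-[(Z)-prop-1-enyl]cyclohex-3-ene-1-carboxylate | CCC1=C[C@@](/C=C/c2ccccc2)(CC)[C@](CC)(C(=O)OCC=C)[C@@H]([C@H](C)CO[Si](C)(C)C(C)(C)C)[C@@H]1/C=C\C | intermediate
27 | prop-2-enyl 1,2,4-triethyl-6-(1-hydroxypropan-2-yl)-2-[(E)-2-phenylethenyl]-5-[(Z)-prop-1-enyl]cyclohex-3-ene-1-carboxylate | CCC1=C[C@@](/C=C/c2ccccc2)(CC)[C@](CC)(C(=O)OCC=C)[C@@H]([C@H](C)CO)[C@@H]1/C=C\C | intermediate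
28 | 2-{2,3,5-triethyl-3-[(E)-2-phenylethenyl]-2-(prop-2-enyloxycarbonyl)-6-[(Z)-prop-1-enyl]cyclohex-4-en-1-yl}propanoic acid | CCC1=C[C@@](/C=C/c2ccccc2)(CC)[C@](CC)(C(=O)OCC=C)[C@@H]([C@H](C)C(=O)O)[C@@H]1/C=C\C | intermediate
29 | Se-phenyl 2-{2,3,5-triethyl-3-[(E)-2-phenylethenyl]-2-(prop-2-enyloxycarbonyl)-6-[(Z)-prop-1-enyl]cyclohex-4-en-1-yl}propaneselenoate | CCC1=C[C@@](/C=C/c2ccccc2)(CC)[C@](CC)(C(=O)OCC=C)[C@@H]([C@H](C)C(=O)[Se]c2ccccc2)[C@@H]1/C=C\C | intermediate
30 | acyl radical from 29 (radical centre at C2) | CCC1=C[C@@](/C=C/c2ccccc2)(CC)[C@](CC)(C(=O)OCC=C)[C@@H]([C@H](C)[C]=O)[C@@H]1/C=C\C | intermediate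
31 | cyclised secondary alkyl radical (radical centre on the carbon attached to C1) | CCC1=C[C@@](/C=C/c2ccccc2)(CC)[C@](CC)(C(=O)OCC=C)[C@@H]2[C@@H]1[C@H]([CH]C)C(=O)[C@H]2C | intermediate
32 | prop-2-enyl 1,4,5,7-tetraethyl-3-methyl-2-oxo-5-[(E)-2-phenylethenyl]-2,3,3a,4,5,7a-hexahydro-1H-indene-4-carboxylate | CCC1=C[C@@](/C=C/c2ccccc2)(CC)[C@](CC)(C(=O)OCC=C)[C@@H]2[C@@H]1[C@H](CC)C(=O)[C@H]2C | intermediate
33 | 1,4,5,7-tetraethyl-3-methyl-2-oxo-5-[(E)-2-phenylethenyl]-2,3,3a,4,5,7a-hexahydro-1H-indene-4-carboxylic acid (CNP0324606.3) | CCC1=C[C@@](/C=C/c2ccccc2)(CC)[C@](CC)(C(=O)O)[C@@H]2[C@@H]1[C@H](CC)C(=O)[C@H]2C | target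

## Step count and least certain steps

Total: 19 steps. Longest linear sequence: 18 steps (steps 1–4 and 6–19, from 1); step 5 is a one-step side branch.

**Step 13 (key step).** Two processes can compete with the concerted shift. The tertiary, doubly allylic C7–O bond of the silyl ketene acetal may ionise, which would lead to elimination or to loss of stereospecificity at C5. Alternatively, the boat that must bring two fully substituted carbons together may be reached only at temperatures where the 1,5-diene begins to undergo Cope rearrangement.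

Fallback, from 20 back to 25: the C4–C5 bond is formed by an ionic ring closure instead of a sigmatropic one. Compound 20 is converted with LiN(i-Pr)2 and Me3SiCl into the tert-butyl trimethylsilyl ketene acetal, (6E,8E)-1-tert-butoxy-3-[1-(tert-butyldimethylsilyloxy)propan-2-yl]-2,5,7-triethyl-9-phenyl-4-[(Z)-prop-1-enyl]-1,5-bis(trimethylsilyloxy)nona-1,6,8-triene F1. Catalytic Me3SiOTf in CH2Cl2 at −78 °C then ionises the tertiary dienylic silyl ether on purpose, and the pentadienyl cation is captured at C5 by the ketene acetal carbon in a six-membered chair (intramolecular Mukaiyama-type allylic alkylation). This gives tert-butyl 6-[1-(tert-butyldimethylsilyloxy)propan-2-yl]-1,2,4-triethyl-2-[(E)-2-phenylethenyl]-5-[(Z)-prop-1-enyl]cyclohex-3-ene-1-carboxylate F2. Me3SiOTf with 2,6-lutidine followed by aqueous work-up cleaves the tert-butyl ester to 25. Stereocontrol at C4/C5 would rest on a chair with the C3a and C7a substituents equatorial; this is less rigid than the boat of the sigmatropic route and would have to be checked.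

**Step 6.** The hindered lactone enolate may transfer a proton from 5 or from the ynone, or add in conjugate fashion to the ynone, instead of adding to its carbonyl. The tertiary lithium aldolate may revert before it is silylated. The discrimination between ethyl and alkynyl in the chair may be incomplete.

Fallback, from 5 and 10 back to 14: the Michael addition is run as before, but the lactone enolate is quenched with N-bromosuccinimide to give tert-butyl 2-(3-bromo-5-methyl-2-oxooxan-4-yl)butanoate F3. A Reformatsky reaction of F3 with activated zinc and 9 in THF generates the zinc enolate under non-basic conditions in the presence of the ketone. Zinc aldolates do not revert readily, and silylation (Me3SiCl, imidazole) gives 14 through the same chair model.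

**Step 10.** Hydrozirconation of an internal alkyne next to a quaternary carbon may be slow or regiochemically incomplete. The reagent may begin to isomerise the (Z)-propenyl group, or the alkenylmetal may be protonated before it couples.

Fallback, from 17 back to 20: copper-catalysed borylation (CuCl, NaOt-Bu, Xantphos, B2pin2, MeOH) adds H and boron syn, with boron on the alkyne carbon remote from the oxygenated quaternary centre. This gives the isolable alkenylboronate, tert-butyl 3-[1-(tert-butyldimethylsilyloxy)propan-2-yl]-2,5-diethyl-4-[(Z)-prop-1-enyl]-7-(4,4,5,5-tetramethyl-1,3,2-dioxaborolan-2-yl)-5-trimethylsilyloxynon-6-enoate F4, with boron on C5 of the target numbering, trans to C7. Suzuki–Miyaura coupling with 18 (Pd(dppf)Cl2, K3PO4, THF/H2O) then gives 20.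

**Step 18.** The acyl radical may lose CO before it cyclises, or close in the 6-endo mode. The cyclised radical may abstract an allylic hydrogen from the CH2 of the C7 ethyl group (1,5-transfer) before the stannane reduces it, which would move the ring alkene.

Fallback, from 27 back to 32: Dess–Martin oxidation of 27 gives the aldehyde, prop-2-enyl 1,2,4-triethyl-6-(1-oxopropan-2-yl)-2-[(E)-2-phenylethenyl]-5-[(Z)-prop-1-enyl]cyclohex-3-ene-1-carboxylate F5. SmI2 with HMPA and t-BuOH in THF generates the ketyl radical anion, which cannot lose CO and adds 5-exo to the propenyl group. This gives the cyclopentanol, prop-2-enyl 1,4,5,7-tetraethyl-2-hydroxy-3-methyl-5-[(E)-2-phenylethenyl]-2,3,3a,4,5,7a-hexahydro-1H-indene-4-carboxylate F6. Dess–Martin oxidation and the same DBU equilibration give 32.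

## Further compounds

F1 | step 13 | (6E,8E)-1-tert-butoxy-3-[1-(tert-butyldimethylsilyloxy)propan-2-yl]-2,5,7-triethyl-9-phenyl-4-[(Z)-prop-1-enyl]-1,5-bis(trimethylsilyloxy)nona-1,6,8-triene | CC(C)(C)[Si](C)(C)OC[C@@H](C)[C@H](C(CC)=C(O[Si](C)(C)C)OC(C)(C)C)[C@H](/C=C\C)[C@@](O[Si](C)(C)C)(CC)/C=C(CC)/C=C/c1ccccc1
F2 | step 13 | tert-butyl 6-[1-(tert-butyldimethylsilyloxy)propan-2-yl]-1,2,4-triethyl-2-[(E)-2-phenylethenyl]-5-[(Z)-prop-1-enyl]cyclohex-3-ene-1-carboxylate | CCC1=C[C@@](/C=C/c2ccccc2)(CC)[C@](CC)(C(=O)OC(C)(C)C)[C@@H]([C@H](C)CO[Si](C)(C)C(C)(C)C)[C@@H]1/C=C\C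
F3 | step 6 | tert-butyl 2-(3-bromo-5-methyl-2-oxooxan-4-yl)butanoate | O=C1OC[C@@H](C)[C@H](C(CC)C(=O)OC(C)(C)C)C1Br
F4 | step 10 | tert-butyl 3-[1-(tert-butyldimethylsilyloxy)propan-2-yl]-2,5-diethyl-4-[(Z)-prop-1-enyl]-7-(4,4,5,5-tetramethyl-1,3,2-dioxaborolan-2-yl)-5-trimethylsilyloxynon-6-enoate | CC(C)(C)[Si](C)(C)OC[C@@H](C)[C@H](C(CC)C(=O)OC(C)(C)C)[C@H](/C=C\C)[C@@](O[Si](C)(C)C)(CC)/C=C(CC)/B1OC(C)(C)C(C)(C)O1
F5 | step 18 | prop-2-enyl 1,2,4-triethyl-6-(1-oxopropan-2-yl)-2-[(E)-2-phenylethenyl]-5-[(Z)-prop-1-enyl]cyclohex-3-ene-1-carboxylate | CCC1=C[C@@](/C=C/c2ccccc2)(CC)[C@](CC)(C(=O)OCC=C)[C@@H]([C@H](C)C=O)[C@@H]1/C=C\C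
F6 | step 18 | prop-2-enyl 1,4,5,7-tetraethyl-2-hydroxy-3-methyl-5-[(E)-2-phenylethenyl]-2,3,3a,4,5,7a-hexahydro-1H-indene-4-carboxylate | CCC1=C[C@@](/C=C/c2ccccc2)(CC)[C@](CC)(C(=O)OCC=C)[C@@H]2[C@@H]1[C@H](CC)C(O)[C@H]2C
A1 | alternative 1 | all-trans 2-ethyl-5-methyl-3-[(S)-1-(tert-butyldimethylsilyloxy)ethyl]-4-[2-(tert-butyldimethylsilyloxy)ethyl]cyclopentan-1-one | C[C@H](O[Si](C)(C)C(C)(C)C)[C@H]1[C@H](CC)C(=O)[C@@H](C)[C@@H]1CCO[Si](C)(C)C(C)(C)C
A2 | alternative 1 | (3E,6E,8S)-1,8-bis(tert-butyldimethylsilyloxy)-6-ethyl-4-methylnona-3,6-dien-5-one | C[C@H](O[Si](C)(C)C(C)(C)C)/C=C(CC)/C(=O)/C(C)=C/CCO[Si](C)(C)C(C)(C)C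
A3 | alternative 2 | methyl ester of the C2 ethylene ketal of the target | CCC1=C[C@@](/C=C/c2ccccc2)(CC)[C@](CC)(C(=O)OC)[C@@H]2[C@@H]1[C@H](CC)C3(OCCO3)[C@H]2C
A4 | alternative 2 | 5-bromo-1,5,6,8-tetraethyl-2,2-(ethylenedioxy)-3-methyl-6-[(E)-2-phenylethenyl]-2,3,3a,5,6,8a-hexahydroazulen-4(1H)-one | CCC1=C[C@@](/C=C/c2ccccc2)(CC)[C@](CC)(Br)C(=O)[C@@H]2[C@@H]1[C@H](CC)C3(OCCO3)[C@H]2C
A5 | alternative 3 | methyl 1,4,5,7-tetraethyl-3-methyl-2-oxo-5-[(E)-2-phenylethenyl]-2,3,3a,4,5,7a-hexahydro-1H-indene-4-carboxylate | CCC1=C[C@@](/C=C/c2ccccc2)(CC)[C@](CC)(C(=O)OC)[C@@H]2[C@@H]1[C@H](CC)C(=O)[C@H]2C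
A6 | alternative 3 | methyl (E)-2,3-diethyl-2-{3-ethyl-2-[(Z)-1-iodobut-1-en-2-yl]-5-methyl-4-oxocyclopentyl}-5-phenylpent-3-enoate | I/C=C(CC)\[C@H]1[C@H](CC)C(=O)[C@@H](C)[C@@H]1[C@@](CC)(C(=O)OC)/C(CC)=C/Cc1ccccc1
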